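The lactone (O1, C2 carbonyl, C3 methylene-bearing, C4 carboxyl-bearing, C5 alkyl-bearing) is disconnected at O1–C5. The plan exploits the O–C5–C4–CO2H array of this ring: the C4 carboxyl and the C5 oxygen are first tied into a temporary trans-oxetan-2-one, which masks that acid and makes C5–O a strained leaving group. In the key step the carboxylate of the acetic acid arm on C4 (future C2 and C3) attacks C5 with inversion; strain release closes the five-membered ring and frees the C4 acid in one operation. The precursor comes from an asymmetric ketene–aldehyde cycloaddition and a trans-selective enolate alkylation; the exocyclic methylene is installed last.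

Key step: step 5

Remark: O1 and C2–C5 in the Why lines are the lactone atoms defined above; systematic names carry their own locants.

Assumption: O-trimethylsilylquinine is taken to give the (S)-oxetanone in step 3; if the sense is the opposite, the pseudoenantiomeric O-trimethylsilylquinidine is used and nothing else changes.

Step 1
Reactants: 1 16-hydroxyhexadecanoic acid; 2 benzyl bromide
Product: 3 benzyl 16-hydroxyhexadecanoate
Conditions: BnBr, KHCO3, DMF, rt
Reagents that add atoms: benzyl bromide, BrCc1ccccc1
Why: Chemoselective carboxylate O-alkylation (SN2 esterification), since KHCO3 ionises only the acid and the primary alcohol stays free; no stereocenter is formed.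

Step 2
Reactants: 3 benzyl 16-hydroxyhexadecanoate
Product: 4 benzyl 16-oxohexadecanoate
Conditions: TEMPO (10 mol %), PhI(OAc)2, CH2Cl2, rt
Reagents that add atoms: none
Why: Oxoammonium-mediated (TEMPO) oxidation of a primary alcohol should stop at the aldehyde and leave the benzyl ester untouched.

Step 3
Reactants: 4 benzyl 16-oxohexadecanoate; 5 acetyl chloride
Product: 6 benzyl 15-[(2S)-4-oxooxetan-2-yl]pentadecanoate
Conditions: AcCl (slow addition), iPr2NEt, O-trimethylsilylquinine (10 mol %), LiClO4, CH2Cl2/Et2O, −78 °C
Reagents that add atoms: acetyl chloride, CC(=O)Cl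
Why: Catalytic asymmetric acyl halide–aldehyde cyclocondensation (alkaloid-catalysed ketene–aldehyde [2+2] cycloaddition), in which ketene made in the flask is bound as an acylammonium enolate that adds to the LiClO4-activated aldehyde and lactonises, the quinine-derived catalyst selecting the aldehyde face and so setting C5 as (S) in the oxetanone.

Step 4
Reactants: 6 benzyl 15-[(2S)-4-oxooxetan-2-yl]pentadecanoate; 7 benzyl bromoacetate
Product: 9 benzyl 15-[(2S,3S)-3-(2-(benzyloxy)-2-oxoethyl)-4-oxooxetan-2-yl]pentadecanoate, via lithium enolate 8 (not isolated)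
Conditions: LiN(SiMe3)2 (1.05 equiv), THF, −78 °C; then BrCH2CO2Bn, DMPU, −78 → −50 °C; AcOH quench
Reagents that add atoms: benzyl bromoacetate, BrCC(=O)OCc1ccccc1; LiN(SiMe3)2, [Li+].C[Si](C)(C)[N-][Si](C)(C)C (lithium only in 8)
Why: Alkylation of a β-lactone enolate, in which the more acidic ring α-CH2 should be deprotonated in preference to the remote ester, β-elimination is stereoelectronically blocked in the four-membered ring at −78 °C, and the electrophile enters anti to the C5 alkyl chain (1,2-induction), which sets C4 and gives the trans (2S,3S) oxetanone.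

Step 5
Reactants: 9 benzyl 15-[(2S,3S)-3-(2-(benzyloxy)-2-oxoethyl)-4-oxooxetan-2-yl]pentadecanoate
Product: 11 (2R,3S)-2-(14-carboxytetradecyl)-5-oxooxolane-3-carboxylic acid, via diacid oxetanone 10 (not isolated)
Conditions: H2 (1 atm), 10% Pd/C, EtOAc, rt; filter, concentrate; then Cs2CO3 (2.2 equiv), DMF (0.02 M), rt; 1 M HCl
Reagents that add atoms: none
Why: Hydrogenolysis frees both acids without touching the oxetanone, and the cesium carboxylate of the CH2CO2H arm then attacks C5 from the side opposite the ring oxygen (SN2 alkyl–oxygen scission), expelling the C4 carboxylate, with release of the four-ring strain making the step irreversible. The closest known reaction type is the ring opening of β-lactones at the β-carbon by carboxylates with inversion (the propagation step of carboxylate-initiated β-butyrolactone polymerisation), run here intramolecularly. The five-membered ring closes in the 5-exo-tet mode: O1, C2, C3, C4 and C5 form the ring and the leaving oxygen is exocyclic. C5 is the only centre that changes, (S) in the oxetanone becoming (R) in the oxolanone by inversion, while C4 is untouched; because arm and alkyl chain are trans on the four-membered ring, inversion at C5 places the alkyl chain trans to the liberated C4 acid. The step needs attack at C5 and not at the lactone carbonyl (acyl transfer through a cyclic anhydride would re-lactonise with retention and give the cis isomer), which a soft carboxylate in a dipolar aprotic medium, where an alkoxide is a very poor leaving group, should secure; the remote chain carboxylate cannot compete with five-ring closure at high dilution.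

Step 6
Reactants: 11 (2R,3S)-2-(14-carboxytetradecyl)-5-oxooxolane-3-carboxylic acid; 12 magnesium methyl carbonate MeOMgOCO2Me (Stiles reagent); 13 formaldehyde
Product: 15 (2R,3S)-2-(14-carboxytetradecyl)-4-methylidene-5-oxooxolane-3-carboxylic acid, via alpha-carboxy lactone 14 (not isolated)
Conditions: MeOMgOCO2Me (2 M in DMF, excess), 130 °C; cold 6 M HCl, extract; crude acid, 37% aq. CH2O, PhNHMe, AcOH, NaOAc, rt
Reagents that add atoms: formaldehyde, C=O; MeOMgOCO2Me, COC(=O)O[Mg]OC (its CO2 unit is present only in 14 and is lost again)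
Why: Stiles carboxylation followed by decarboxylative Mannich methylenation, in which the reagent carboxylates the only lactone α-CH2 (C3) as a magnesium chelate and the resulting malonic-type acid condenses with formaldehyde and N-methylaniline and then loses CO2 and the amine to give the exocyclic alkene, C4 and C5 being untouched and trans being the thermodynamic arrangement.

Compound list
1 | 16-hydroxyhexadecanoic acid | OCCCCCCCCCCCCCCCC(=O)O | starting material
2 | benzyl bromide | BrCc1ccccc1 | starting material
3 | benzyl 16-hydroxyhexadecanoate | OCCCCCCCCCCCCCCCC(=O)OCc1ccccc1 | intermediate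
4 | benzyl 16-oxohexadecanoate | O=CCCCCCCCCCCCCCCC(=O)OCc1ccccc1 | intermediate
5 | acetyl chloride | CC(=O)Cl | starting material
6 | benzyl 15-[(2S)-4-oxooxetan-2-yl]pentadecanoate | O=C(OCc1ccccc1)CCCCCCCCCCCCCC[C@H]1CC(=O)O1 | intermediate
7 | benzyl bromoacetate | BrCC(=O)OCc1ccccc1 | starting material
8 | lithium enolate of 6, lithium (4S)-4-[15-(benzyloxy)-15-oxopentadecyl]-4H-oxet-2-olate | O=C(OCc1ccccc1)CCCCCCCCCCCCCC[C@H]1C=C([O-])O1.[Li+] | intermediate
9 | benzyl 15-[(2S,3S)-3-(2-(benzyloxy)-2-oxoethyl)-4-oxooxetan-2-yl]pentadecanoate (trans) | O=C(OCc1ccccc1)CCCCCCCCCCCCCC[C@@H]1OC(=O)[C@H]1CC(=O)OCc1ccccc1 | intermediate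
10 | 15-[(2S,3S)-3-(carboxymethyl)-4-oxooxetan-2-yl]pentadecanoic acid | OC(=O)CCCCCCCCCCCCCC[C@@H]1OC(=O)[C@H]1CC(=O)O | intermediate
11 | (2R,3S)-2-(14-carboxytetradecyl)-5-oxooxolane-3-carboxylic acid (trans) | OC(=O)CCCCCCCCCCCCCC[C@H]1OC(=O)C[C@@H]1C(=O)O | intermediate
12 | magnesium methyl carbonate, MeOMgOCO2Me (Stiles reagent) | COC(=O)O[Mg]OC | starting material
13 | formaldehyde | C=O | starting material
14 | (2R,3S)-2-(14-carboxytetradecyl)-5-oxooxolane-3,4-dicarboxylic acid (epimers at C4 of the oxolane) | OC(=O)CCCCCCCCCCCCCC[C@H]1OC(=O)C(C(=O)O)[C@@H]1C(=O)O | intermediate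
15 | (2R,3S)-2-(14-carboxytetradecyl)-4-methylidene-5-oxooxolane-3-carboxylic acid | OC(=O)CCCCCCCCCCCCCC[C@H]1OC(=O)C(=C)[C@@H]1C(=O)O | target

Total steps: 6. Longest linear sequence: 6 steps (1 to 15).

Steps most likely to fail

Step 4. The ring enolate may acylate unreacted lactone or fragment before C-alkylation, and competing deprotonation next to the remote ester may divert base and electrophile. The fallback replaces the ring enolate by dianion alkylation of an open-chain β-hydroxy ester. Setting out from 6, ring opening with LiOCH2CH=CH2 (0.2 equiv) in allyl alcohol/THF at −20 °C should give 18-benzyl 1-(prop-2-en-1-yl) (3S)-3-hydroxyoctadecanedioate F1. Fráter–Seebach alkylation (LiN(iPr)2, 2.2 equiv, THF, −78 to −40 °C, then 7, cold quench) should give the anti product 4-benzyl 1-(prop-2-en-1-yl) (2S)-2-[(1S)-16-(benzyloxy)-1-hydroxy-16-oxohexadecyl]butanedioate F2. Pd(PPh3)4 with pyrrolidine removes the allyl ester to give (2S)-4-(benzyloxy)-2-[(1S)-16-(benzyloxy)-1-hydroxy-16-oxohexadecyl]-4-oxobutanoic acid F3. PhSO2Cl in pyridine at 0 °C closes the oxetanone through the activated carboxyl with retention and comes back to the route at 9.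

Step 5. Attack of the arm carboxylate on the lactone carbonyl instead of C5, followed by re-lactonisation with retention, would erode the trans configuration, and adventitious water may hydrolyse the oxetanone. The fallback closes the same O1–C5 bond by sulfonate displacement in an open-chain substrate. Setting out from 9, acyl opening with LiOCH2Ph (0.2 equiv) in benzyl alcohol/THF at −40 °C should give dibenzyl (2S)-2-[(1S)-16-(benzyloxy)-1-hydroxy-16-oxohexadecyl]butanedioate F4. MsCl and Et3N in CH2Cl2 at −20 °C give dibenzyl (2S)-2-[(1S)-16-(benzyloxy)-1-(methanesulfonyloxy)-16-oxohexadecyl]butanedioate F5. Hydrogenolysis (H2, Pd/C, EtOAc) frees (2S)-2-[(1S)-15-carboxy-1-(methanesulfonyloxy)pentadecyl]butanedioic acid F6, which is not isolated. With NaHCO3 in DMF at 40 °C the arm carboxylate should displace the mesylate at C5 with inversion (5-exo-tet), and the sequence comes back to the route at 11.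

Step 6. Prolonged heating with the magnesium reagent may leave carboxylation incomplete, and the new alkene may migrate into the ring during the Mannich stage. The fallback is direct aminomethylation of the lactone enolate. Setting out from 11, LiN(SiMe3)2 (3.3 equiv, THF, −78 °C) forms the dicarboxylate lactone enolate, which is trapped with [Me2N=CH2]I (Eschenmoser salt) to give (2R,3S)-2-(14-carboxytetradecyl)-4-[(dimethylamino)methyl]-5-oxooxolane-3-carboxylic acid F7. MeI in MeOH gives 1-[(4S,5R)-4-carboxy-5-(14-carboxytetradecyl)-2-oxooxolan-3-yl]-N,N,N-trimethylmethanaminium iodide F8. Aqueous NaHCO3/EtOAc eliminates the amine and comes back to the route at 15.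

Further compounds
F1 | step 4 | 18-benzyl 1-(prop-2-en-1-yl) (3S)-3-hydroxyoctadecanedioate | C=CCOC(=O)C[C@@H](O)CCCCCCCCCCCCCCC(=O)OCc1ccccc1
F2 | step 4 | 4-benzyl 1-(prop-2-en-1-yl) (2S)-2-[(1S)-16-(benzyloxy)-1-hydroxy-16-oxohexadecyl]butanedioate | C=CCOC(=O)[C@@H](CC(=O)OCc1ccccc1)[C@@H](O)CCCCCCCCCCCCCCC(=O)OCc1ccccc1
F3 | step 4 | (2S)-4-(benzyloxy)-2-[(1S)-16-(benzyloxy)-1-hydroxy-16-oxohexadecyl]-4-oxobutanoic acid | OC(=O)[C@@H](CC(=O)OCc1ccccc1)[C@@H](O)CCCCCCCCCCCCCCC(=O)OCc1ccccc1
F4 | step 5 | dibenzyl (2S)-2-[(1S)-16-(benzyloxy)-1-hydroxy-16-oxohexadecyl]butanedioate | O=C(OCc1ccccc1)[C@@H](CC(=O)OCc1ccccc1)[C@@H](O)CCCCCCCCCCCCCCC(=O)OCc1ccccc1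
F5 | step 5 | dibenzyl (2S)-2-[(1S)-16-(benzyloxy)-1-(methanesulfonyloxy)-16-oxohexadecyl]butanedioate | O=C(OCc1ccccc1)[C@@H](CC(=O)OCc1ccccc1)[C@@H](OS(C)(=O)=O)CCCCCCCCCCCCCCC(=O)OCc1ccccc1
F6 | step 5 | (2S)-2-[(1S)-15-carboxy-1-(methanesulfonyloxy)pentadecyl]butanedioic acid | OC(=O)[C@@H](CC(=O)O)[C@@H](OS(C)(=O)=O)CCCCCCCCCCCCCCC(=O)O
F7 | step 6 | (2R,3S)-2-(14-carboxytetradecyl)-4-[(dimethylamino)methyl]-5-oxooxolane-3-carboxylic acid (epimers at C4 of the oxolane) | OC(=O)CCCCCCCCCCCCCC[C@H]1OC(=O)C(CN(C)C)[C@@H]1C(=O)O
F8 | step 6 | 1-[(4S,5R)-4-carboxy-5-(14-carboxytetradecyl)-2-oxooxolan-3-yl]-N,N,N-trimethylmethanaminium iodide | OC(=O)CCCCCCCCCCCCCC[C@H]1OC(=O)C(C[N+](C)(C)C)[C@@H]1C(=O)O.[I-]
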